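**Retrosynthetic overview**
1. Target 20 ⇒ triol ketone 15. Both esters go on last. C7=C11 comes from an acetone aldol at C7 and an E1cB loss of acetate, run in the same operation as the C4 acetylation.
2. 3β,4α-Diol 13 ⇒ α-ketol 12 ⇒ ring A enone 10. H and OH are added across C4=C5, then C3=O is reduced under direction from the new OH.
3. Decalin enedione 10 ⇒ hydrindenedione 4 + CH2Br2. This is the key one-carbon ring enlargement: a 1,2-shift of quaternary C10 places C9 between C10 and C8.
4. 4 ⇒ 2-methylcyclopentane-1,3-dione 1 + ethyl vinyl ketone 2, by a desymmetrising annulation that sets C10.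
5. Ring order: the five-membered ring is bought in 1, ring A is closed in step 1, and the five-membered ring is enlarged to ring B in step 2.

Assumption: the SMILES is taken literally, that is a trans-decalin with 10β-methyl and 5α-H, a 3β-ester and 4α-acetate that are trans-diequatorial, and an (R)-2-methylbutanoate whose acid is bought as the single enantiomer; comments use eudesmane numbering.

**Step 1**
Reactants: 1 2-methylcyclopentane-1,3-dione; 2 pent-1-en-3-one (ethyl vinyl ketone)
Product: 4 (7aS)-4,7a-dimethyl-2,3,7,7a-tetrahydro-1H-indene-1,5(6H)-dione, via triketone 3 (not isolated)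
Conditions: H2O, AcOH (cat.), 70 °C; concentrate; L-phenylalanine (1.0 equiv, recovered), D-camphorsulfonic acid (0.5 equiv), MeCN, 30 to 70 °C; recrystallise
Reagents that add atoms: none
Why: Michael addition followed by a Hajos–Parrish–Eder–Sauer–Wiechert aldol condensation, in which the L-phenylalanine enamine of the ethyl ketone attacks only one of the two enantiotopic ring carbonyls and so fixes quaternary C10 as S (β-methyl); a primary amino acid is the proven choice for ethyl ketones.

**Step 2**
Reactants: 4 (7aS)-4,7a-dimethyl-2,3,7,7a-tetrahydro-1H-indene-1,5(6H)-dione; 5 dibromomethane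
Product: 10 (4aR)-1,4a-dimethyl-4,4a,7,8-tetrahydronaphthalene-2,6(3H,5H)-dione, via potassium dienolate 6 (not isolated), via dibromomethyl alkoxide 7 (not isolated), via lithium carbenoid 8 (not isolated), via ring-enlarged bis-enolate 9 (not isolated)
Conditions: KH (1.0 equiv), THF, 0 °C; CH2Br2 (1.3 equiv), LDA (1.3 equiv), −95 °C; n-BuLi (2.6 equiv), −95 to 0 °C; 2 M HCl, THF, 23 °C
Reagents that add atoms: dibromomethane 5, BrCBr
Why: Proposed new method: a one-flask, dienolate-masked β-oxido carbenoid ring enlargement of an unprotected enedione; KH removes the most acidic proton (γ-H at C6), so the ring A enone becomes the extended dienolate 6, which (a) no longer accepts nucleophiles at C3, (b) can no longer serve as electron sink for a vinylogous retro-aldol cleavage of C8–C10 that would racemise C10, and (c) makes C10 an electron-rich, allylic, fully substituted migrating group; LiCHBr2 then adds to the only free carbonyl (C8) anti to the angular methyl, Br/Li exchange gives carbenoid 8, and the alkoxide pushes the more substituted C10 in a concerted suprafacial 1,2-shift (retention at C10) onto the electrophilic carbenoid carbon with loss of LiBr, so the new CH2 (C9) sits between C10 and C8; acid protonates 9 and equilibrates the double bond to the most stable tetrasubstituted C4=C5 enone; the closest known reaction type is the semipinacol-like β-oxido carbenoid ring enlargement of simple cycloalkanones with LiCHBr2 and n-BuLi (more substituted carbon migrates), combined with the in situ enolate masking of steroidal 4-en-3-ones used in 17-ethynylations; what is new is the anionic mask, the second carbonyl group left unprotected, and a quaternary stereocentre as the migrating carbon.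

**Step 3**
Reactants: 10 (4aR)-1,4a-dimethyl-4,4a,7,8-tetrahydronaphthalene-2,6(3H,5H)-dione
Product: 12 (1S,4aR,8aR)-1-hydroxy-1,4a-dimethyldecahydronaphthalene-2,6-dione, via tertiary hydroperoxide 11 (not isolated)
Conditions: Mn(dpm)3 (10 mol %), PhSiH3 (2 equiv), O2 (1 atm), i-PrOH/CH2Cl2, 0 to 23 °C; then P(OEt)3
Reagents that add atoms: dioxygen, O=O
Why: Mukaiyama-type hydrogen-atom-transfer hydration of an enone (reductive α-hydroxylation), in which the manganese hydride delivers H to C5 from the α face opposite the axial C10 methyl (trans-decalin, 5R), the C4 α-keto radical takes up O2 from the same open α face (equatorial C–O, axial methyl, 4S), and the isolated C8 ketone is inert.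

**Step 4**
Reactants: 12 (1S,4aR,8aR)-1-hydroxy-1,4a-dimethyldecahydronaphthalene-2,6-dione
Product: 13 (4aR,5S,6S,8aR)-5,6-dihydroxy-5,8a-dimethyloctahydronaphthalen-2(1H)-one
Conditions: Me4NBH(OAc)3 (3 equiv), MeCN/AcOH 1:1, −25 °C
Reagents that add atoms: none
Why: Hydroxyl-directed triacetoxyborohydride reduction (Saksena–Evans type), in which only hydride bound through the 4α-OH is reactive enough, so C3=O is reduced while the unassisted C8 ketone survives, and hydride enters axially from the α face (the β face is blocked by the axial C4 and C10 methyls) to give the equatorial 3β-alcohol (3S) and hence the trans-diequatorial diol.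

**Step 5**
Reactants: 13 (4aR,5S,6S,8aR)-5,6-dihydroxy-5,8a-dimethyloctahydronaphthalen-2(1H)-one; 14 acetone
Product: 15 (3R,4aR,5S,6S,8aR)-5,6-dihydroxy-3-(2-hydroxypropan-2-yl)-5,8a-dimethyloctahydronaphthalen-2(1H)-one
Conditions: LDA (3.3 equiv), THF, −78 °C; ZnCl2 (2 equiv); acetone (5 equiv), −78 to −40 °C; aq. NH4Cl
Reagents that add atoms: acetone 14, CC(C)=O
Why: Aldol addition of a zinc enolate, in which LDA first deprotonates both OH groups and then takes the less hindered C7 proton (C9 is neopentyl), zinc holds the aldolate against retro-aldol, and the side chain sits equatorial (7R), a centre that is erased in step 7.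

**Step 6**
Reactants: 15 (3R,4aR,5S,6S,8aR)-5,6-dihydroxy-3-(2-hydroxypropan-2-yl)-5,8a-dimethyloctahydronaphthalen-2(1H)-one; 16 (R)-2-methylbutanoic acid
Product: 17 (1S,2S,4aR,7R,8aR)-1-hydroxy-7-(2-hydroxypropan-2-yl)-1,4a-dimethyl-6-oxodecahydronaphthalen-2-yl (2R)-2-methylbutanoate
Conditions: DCC (1.3 equiv), DMAP (0.1 equiv), CH2Cl2, 0 to 23 °C
Reagents that add atoms: (R)-2-methylbutanoic acid 16, CC[C@@H](C)C(=O)O
Why: Steglich esterification, in which only the secondary equatorial 3β-OH is acylated, both tertiary alcohols are inert, neither C3 nor the α-centre of 16 is touched, and any trace of the enantiomeric decalin becomes a separable diastereomer.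

**Step 7**
Reactants: 17 (1S,2S,4aR,7R,8aR)-1-hydroxy-7-(2-hydroxypropan-2-yl)-1,4a-dimethyl-6-oxodecahydronaphthalen-2-yl (2R)-2-methylbutanoate; 18 acetic anhydride
Product: 20 (1S,2S,4aR,8aR)-1-acetoxy-1,4a-dimethyl-6-oxo-7-(propan-2-ylidene)decahydronaphthalen-2-yl (2R)-2-methylbutanoate (CNP0111007.1), via bis-acetate 19 (not isolated)
Conditions: Ac2O (8 equiv), Sc(OTf)3 (5 mol %), MeCN, −20 to 0 °C; aq. NaHCO3 wash; crude in toluene, DBU (3 equiv), 40 °C
Reagents that add atoms: acetic anhydride 18, CC(=O)OC(C)=O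
Why: Sc(OTf)3-catalysed acetylation of tertiary alcohols followed by E1cB elimination, in which both tertiary OH groups are acetylated at low temperature without ionisation, DBU then removes the acidic C7–H and expels only the β-acetoxy group to give the conjugated tetrasubstituted C7=C11 alkene (any isopropenyl isomer is drawn into conjugation), and the C4 acetate stays because no carbonyl acidifies a neighbouring C–H.

**Compound list**
1 | 2-methylcyclopentane-1,3-dione | CC1C(=O)CCC1=O | starting material
2 | pent-1-en-3-one (ethyl vinyl ketone) | CCC(=O)C=C | starting material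
3 | 2-methyl-2-(3-oxopentyl)cyclopentane-1,3-dione | CCC(=O)CCC1(C)C(=O)CCC1=O | intermediate
4 | (7aS)-4,7a-dimethyl-2,3,7,7a-tetrahydro-1H-indene-1,5(6H)-dione | O=C1CC[C@]2(C)C(=O)CCC2=C1C | intermediate
5 | dibromomethane | BrCBr | starting material
6 | potassium (7aS)-4,7a-dimethyl-1-oxo-2,6,7,7a-tetrahydro-1H-inden-5-olate (extended dienolate) | [K+].[O-]C1=C(C)C2=CCC(=O)[C@@]2(C)CC1 | intermediate
7 | lithium potassium salt of (1S,7aS)-1-(dibromomethyl)-4,7a-dimethyl-2,6,7,7a-tetrahydro-1H-indene-1,5-diol (CHBr2 anti to the angular methyl) | [K+].[Li+].[O-]C1=C(C)C2=CC[C@@]([O-])(C(Br)Br)[C@@]2(C)CC1 | intermediate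
8 | β-oxido carbenoid, the 1-[bromo(lithio)methyl] analogue of 7 | [K+].[Li+].[O-]C1=C(C)C2=CC[C@@]([O-])(C([Li])Br)[C@@]2(C)CC1 | intermediate
9 | lithium potassium (4aR)-1,4a-dimethyl-3,4,4a,7-tetrahydronaphthalene-2,6-diolate | [K+].[Li+].[O-]C1=C(C)C2=CCC([O-])=C[C@@]2(C)CC1 | intermediate
10 | (4aR)-1,4a-dimethyl-4,4a,7,8-tetrahydronaphthalene-2,6(3H,5H)-dione | O=C1CC[C@]2(C)CC(=O)CCC2=C1C | intermediate
11 | (1S,4aR,8aR)-1-hydroperoxy-1,4a-dimethyldecahydronaphthalene-2,6-dione | O=C1CC[C@]2(C)CC(=O)CC[C@H]2[C@]1(C)OO | intermediate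
12 | (1S,4aR,8aR)-1-hydroxy-1,4a-dimethyldecahydronaphthalene-2,6-dione (trans-decalin, 4α-OH equatorial) | O=C1CC[C@]2(C)CC(=O)CC[C@H]2[C@]1(C)O | intermediate
13 | (4aR,5S,6S,8aR)-5,6-dihydroxy-5,8a-dimethyloctahydronaphthalen-2(1H)-one (3β,4α-diol) | O[C@H]1CC[C@]2(C)CC(=O)CC[C@H]2[C@]1(C)O | intermediate
14 | acetone | CC(C)=O | starting material
15 | (3R,4aR,5S,6S,8aR)-5,6-dihydroxy-3-(2-hydroxypropan-2-yl)-5,8a-dimethyloctahydronaphthalen-2(1H)-one | O[C@H]1CC[C@]2(C)CC(=O)[C@@H](C(C)(C)O)C[C@H]2[C@]1(C)O | intermediate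
16 | (R)-2-methylbutanoic acid | CC[C@@H](C)C(=O)O | starting material
17 | (1S,2S,4aR,7R,8aR)-1-hydroxy-7-(2-hydroxypropan-2-yl)-1,4a-dimethyl-6-oxodecahydronaphthalen-2-yl (2R)-2-methylbutanoate | CC[C@@H](C)C(=O)O[C@H]1CC[C@]2(C)CC(=O)[C@@H](C(C)(C)O)C[C@H]2[C@]1(C)O | intermediate
18 | acetic anhydride | CC(=O)OC(C)=O | starting material
19 | (1S,2S,4aR,7R,8aR)-1-acetoxy-7-(2-acetoxypropan-2-yl)-1,4a-dimethyl-6-oxodecahydronaphthalen-2-yl (2R)-2-methylbutanoate | CC[C@@H](C)C(=O)O[C@H]1CC[C@]2(C)CC(=O)[C@@H](C(C)(C)OC(C)=O)C[C@H]2[C@]1(C)OC(C)=O | intermediate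
20 | (1S,2S,4aR,8aR)-1-acetoxy-1,4a-dimethyl-6-oxo-7-(propan-2-ylidene)decahydronaphthalen-2-yl (2R)-2-methylbutanoate | CC[C@@H](C)C(=O)O[C@H]1CC[C@]2(C)CC(=O)C(=C(C)C)C[C@H]2[C@]1(C)OC(C)=O | target

**Total step count:** 7. **Longest linear sequence:** 7 (1 → 4 → 10 → 12 → 13 → 15 → 17 → 20).

**Steps most likely to fail**

Step 2, the proposed new ring enlargement. The risks are incomplete masking, enolisation of C8 in place of addition, and quenching of the carbenoid. The fallback uses known chemistry, sets out from 4 and comes back at 10. Ethane-1,2-dithiol (1.0 equiv) and p-TsOH in AcOH thioketalise only the conjugated carbonyl and leave the double bond in place, giving the spiro-dithiolane F1. LiCHBr2 (CH2Br2, LDA, THF, −78 °C) adds to the one carbonyl that is left, giving the dibromomethyl carbinol F2. n-BuLi (2.1 equiv, −95 to 0 °C) then carries out the classical β-oxido carbenoid ring enlargement with migration of the quaternary carbon, giving the ring-enlarged keto dithiolane F3. MeI and CaCO3 in aqueous MeCN free the enone and deliver 10.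

Step 3, hydrogen-atom transfer to a tetrasubstituted enone. The reaction may be slow, and the facial selectivity at C5 and C4 is not proven. The fallback sets out from 10 and comes back at 12. Ethylene glycol and PPTS in benzene ketalise only the saturated C8 ketone, giving the enone ketal F4. Li in NH3/THF at −78 °C gives the trans-fused enolate, which is trapped with TMSCl/Et3N as the silyl enol ether F5. Rubottom oxidation (mCPBA, NaHCO3, CH2Cl2, 0 °C) from the α face gives the α-silyloxy ketone ketal F6. Finally, 1 M HCl in THF removes the silyl group and the ketal to give 12.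

Step 7, double tertiary acetylation plus elimination on a retro-aldol-prone substrate. The fallback moves both acylations ahead of the C–C bond formation. It sets out from 13 and comes back at 19. Steglich esterification of 13 with 16 gives the hydroxy ester ketone F7. Ac2O, DMAP and Et3N at 50 °C acetylate the single tertiary alcohol, giving the diester ketone F8. Soft enolisation with TiCl4 and Bu3N in CH2Cl2 at −78 °C, followed by acetone (titanium crossed aldol, esters untouched), gives the aldol F9. Ac2O with DMAP converts F9 into 19, which DBU takes on to 20 as in the main route.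

**Further compounds**
F1 | step 2 | (7a'S)-4',7a'-dimethyl-2',3',7',7a'-tetrahydrospiro[1,3-dithiolane-2,5'-inden]-1'(6'H)-one | S3CCSC31CC[C@]2(C)C(=O)CCC2=C1C
F2 | step 2 | (1'S,7a'S)-1'-(dibromomethyl)-4',7a'-dimethyl-1',2',3',6',7',7a'-hexahydrospiro[1,3-dithiolane-2,5'-inden]-1'-ol | S3CCSC31CC[C@]2(C)[C@](O)(C(Br)Br)CCC2=C1C
F3 | step 2 | 2,2-(ethane-1,2-diyldisulfanediyl) thioketal of 10, (4aR), C6 ketone free | S3CCSC31CC[C@]2(C)CC(=O)CCC2=C1C
F4 | step 3 | 6,6-ethylenedioxy ketal of 10, (4aR), enone free | O=C1CC[C@]2(C)CC3(OCCO3)CCC2=C1C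
F5 | step 3 | trans-fused (5α-H, 10β-methyl) C3 trimethylsilyl enol ether (C3=C4) of the C8 ethylene ketal | C[Si](C)(C)OC1=C(C)[C@@H]2CCC3(OCCO3)C[C@@]2(C)CC1
F6 | step 3 | 4α-trimethylsilyl ether and C8 ethylene ketal of 12 | O=C1CC[C@]2(C)CC3(OCCO3)CC[C@H]2[C@]1(C)O[Si](C)(C)C
F7 | step 7 | (1S,2S,4aR,8aR)-1-hydroxy-1,4a-dimethyl-6-oxodecahydronaphthalen-2-yl (2R)-2-methylbutanoate | CC[C@@H](C)C(=O)O[C@H]1CC[C@]2(C)CC(=O)CC[C@H]2[C@]1(C)O
F8 | step 7 | (1S,2S,4aR,8aR)-1-acetoxy-1,4a-dimethyl-6-oxodecahydronaphthalen-2-yl (2R)-2-methylbutanoate | CC[C@@H](C)C(=O)O[C@H]1CC[C@]2(C)CC(=O)CC[C@H]2[C@]1(C)OC(C)=O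
F9 | step 7 | (1S,2S,4aR,7R,8aR)-1-acetoxy-7-(2-hydroxypropan-2-yl)-1,4a-dimethyl-6-oxodecahydronaphthalen-2-yl (2R)-2-methylbutanoate | CC[C@@H](C)C(=O)O[C@H]1CC[C@]2(C)CC(=O)[C@@H](C(C)(C)O)C[C@H]2[C@]1(C)OC(C)=O
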